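The data are calculated on assumed constants, and the scatter is random.

How much E stands in this flask at 2.5 min, and which change raises it?

| setting | Wednesday's | Saturday's | Tuesday's | flask |
|---|---|---|---|---|
| L | 20 mM | 20 mM | 30 mM | 20 mM |
| Z | 0.90 equiv | 1.4 equiv | 1.8 equiv | 1.80 equiv |
| remark | run made earlier | run made earlier | run made earlier |  |
| time |  |  |  | 2.5 min |
| volume of the second phase over the first |  |  |  | 0.50 |

| run | time / s | E / % | L / % |
|---|---|---|---|
| Wednesday's | 10.0 | 1.7 | 97.4 |
| Wednesday's | 15.0 | 3.1 | 95.0 |
| Wednesday's | 25.0 | 7.1 | 92.9 |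
| Wednesday's | 40.0 | 10.6 | 88.7 |
| Wednesday's | 80.0 | 15.8 | 72.8 |
| Wednesday's | 120 | 22.2 | 60.4 |
| Saturday's | 10.0 | 3.4 | 95.7 |
| Saturday's | 25.0 | 10.2 | 89.4 |
| Saturday's | 40.0 | 17.3 | 77.7 |
| Saturday's | 60.0 | 22.8 | 69.7 |
| Saturday's | 90.0 | 30.1 | 54.7 |
| Saturday's | 120 | 37.1 | 38.3 |
| Tuesday's | 10.0 | 4.3 | 92.9 |
| Tuesday's | 20.0 | 11.7 | 86.6 |
| Tuesday's | 30.0 | 15.9 | 80.5 |
| Tuesday's | 60.0 | 25.1 | 57.4 |
| Tuesday's | 120 | 45.0 | 19.9 |

(each reading ± 1 percentage point)

- amount of E at 2.5 min, in percent of the L charged
- the change that raises the amount of E at 2.5 min, in percent of the L charged most ("none" if none brings more than 2 percentage points) (summer / autumn / none)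
- amount of E at 2.5 min, in percent of the L charged, after autumn

- summer: doubling the amount of Z, all else as stated
- autumn: doubling the transfer coefficient of Z, all else as stated

- in the second phase: Z; everything else is in the first
- charges count per volume of the first phase; a concentration in a rate is the amount of a species over the volume of its own phase; every rate counts per litre of the first phase
- the earlier runs hold the two phases in the same ratio of volumes as the flask asked about

Let us follow a molecule of E. We suppose it has one fork: it stays, or it meets an L and both are lost. That is a pseudo-first-order loss that fades as L falls. The shortfall (L lost minus E) then grows by two per meeting. Its coefficient k is the shortfall over twice the L charge times the area under E × L against time, in shares of the charge. The feed f is the L turned into E, per equivalent of Z and per second.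

| Run | Shortfall | Area | k | f |
|---|---|---|---|---|
| Wednesday's | 17.4% | 11.0 s | 0.394 L mol⁻¹ s⁻¹ | 0.00286 s⁻¹ |
| Saturday's | 24.6% | 15.2 s | 0.405 L mol⁻¹ s⁻¹ | 0.00294 s⁻¹ |
| Tuesday's | 35.1% | 13.1 s | 0.445 L mol⁻¹ s⁻¹ | 0.00290 s⁻¹ |

Reading down, Tuesday's shortfall is larger than Saturday's. Yet Tuesday's area is smaller than Saturday's. Tuesday's L charge is higher than Saturday's, and k runs from 0.394 L mol⁻¹ s⁻¹ to 0.445 L mol⁻¹ s⁻¹ down the rows. So the supposed fork survives. The feed per equivalent runs from 0.00286 s⁻¹ to 0.00294 s⁻¹ while the Z charge goes from 0.90 equiv to 1.8 equiv. We carry the means, 0.415 L mol⁻¹ s⁻¹ and 0.00290 s⁻¹.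

Our quantity is the risk number, k times the L charge over f times the equivalents of Z 1.59. With fed share x, meetings come to about B(x²/2 − x³/3), taking E and L as fed, which overstates them. In this flask we reckon 78.3% fed, so we expect a shortfall of 46.6% and E near 55.0%. Together they come to 102% of the L charged, so this shortfall is an upper estimate. Autumn halves B and, by this reckoning, uses up L before the reading, giving about 73.5%. By this reckoning doubling Z gives the same feed, so the two changes tie, and we name autumn as a guess.

The forecast gave 47%, none and 31%: “Neither helps, so best is none.”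

The flask gives 56.2%. The best change is autumn, worth 15 percentage points against 9.9 points for summer, and it reaches 71.2%.

    Q ⇌ Z, rate k1*([Q] - [Z]/K1) per volume of the first phase (partition coefficient = 2.40, kL = 0.00445 s⁻¹)
    L + Q → E (k = 56.1 L mol⁻¹ s⁻¹)
    Q ⇌ D (K = 0.740, k = 0.0634 s⁻¹)
    L + E → J (k = 0.380 L mol⁻¹ s⁻¹)
    Q + E → G (k = 0.819 L mol⁻¹ s⁻¹)

In this flask, L fell from 90.8% at 0.250 min to 13.2% at 2.50 min, and half the turnover of L + Q → E up to the reading was done by 1.05 min. Half that of L + E → J was done by 1.27 min, and at the reading E was made 4.03 times faster than used up, each step taken net. J, which counts two, stands at 29.7%, less than our shortfall.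

At 5.0 mM of L, the risk number is 0.398, a quarter of the flask's, so we expect a shortfall of 11.6%. That neighbour holds 9.67% of J and 62.2% of E.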